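**Strategy.** The target is the hetero-Diels–Alder adduct of (+)-β-pinene and isobutylidene-syncarpic acid, so the route rests on a de novo, enantioselective build of the pinane. Its cyclobutane ring (bridgeheads C1 and C5, gem-dimethyl carbon C6, methylene bridge C7 of the bicyclo[3.1.1]heptane) is cut into two π-bonds: C5=C7 as a ketene and C1=C6 as a trisubstituted alkene. The key step, an intramolecular ketene–alkene [2+2] cycloaddition of the ketene from (R)-5-silyloxy-7-methyloct-6-enoic acid, forms C7–C1 and C5–C6 at once and sets both bridgeheads from one carbinol stereocenter at C2. The tertiary C6 terminus directs the regiochemistry. The C7 carbonyl is then reduced away, C2 becomes the exocyclic alkene, and the dihydropyran ring is closed last.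

Key step: step 5

Assumption: syncarpic acid 14 and the THF solution of Grignard reagent 2 are taken as purchasable; locants C1–C7 follow the pinane unit of the target throughout (C1 and C5 bridgeheads, C2 the spiro carbon, C6 the CMe2 bridge, C7 the CH2 bridge), and primed locants belong to the chromene.

Step 1
Reactants: 1 methyl 5-chloro-5-oxopentanoate; 2 (2-methylprop-1-en-1-yl)magnesium bromide
Product: 3 methyl 7-methyl-5-oxooct-6-enoate
Conditions: CuBr·SMe2 (5 mol %), THF, −78 °C, slow addition of 2 to 1
Reagents that add atoms: none
Why: Copper-catalysed acylation of the alkenyl Grignard reagent by the acid chloride (ketone synthesis) is much faster at −78 °C than attack on the methyl ester or on the β,β-disubstituted enone formed, so it should stop at the ketone.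

Step 2
Reactants: 3 methyl 7-methyl-5-oxooct-6-enoate
Product: 4 methyl (5R)-5-hydroxy-7-methyloct-6-enoate
Conditions: (S)-2-methyl-CBS-oxazaborolidine (20 mol %), catecholborane (1.5 equiv), toluene, −78 °C; then MeOH, aqueous NaHCO3
Reagents that add atoms: none
Why: Corey–Bakshi–Shibata reduction, in which the alkenyl group acts as the large substituent, should give the (5R)-allylic alcohol by 1,2-reduction and so set the only stereocenter that the route takes from outside.

Step 3
Reactants: 4 methyl (5R)-5-hydroxy-7-methyloct-6-enoate
Product: 5 methyl (5R)-5-[(tert-butyldimethylsilyl)oxy]-7-methyloct-6-enoate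
Conditions: TBSCl, imidazole, DMF, 23 °C
Reagents that add atoms: tert-butyldimethylsilyl chloride, CC(C)(C)[Si](C)(C)Cl
Why: Standard silylation of a secondary allylic alcohol, which blocks lactonisation and supplies the bulky group that later steers the cycloaddition.

Step 4
Reactants: 5 methyl (5R)-5-[(tert-butyldimethylsilyl)oxy]-7-methyloct-6-enoate
Product: 6 (5R)-5-[(tert-butyldimethylsilyl)oxy]-7-methyloct-6-enoic acid
Conditions: LiOH·H2O, THF/MeOH/H2O, 23 °C; then 0.5 M HCl to pH 4, 0 °C
Reagents that add atoms: lithium hydroxide, [Li+].[OH-]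
Why: Saponification of the methyl ester leaves the silyl ether untouched, and the mild acidification avoids its loss.

Step 5
Reactants: 6 (5R)-5-[(tert-butyldimethylsilyl)oxy]-7-methyloct-6-enoic acid
Product: 9 (1S,2R,5S)-2-[(tert-butyldimethylsilyl)oxy]-6,6-dimethylbicyclo[3.1.1]heptan-7-one, via acid chloride 7 (not isolated), via ketene 8 (not isolated)
Conditions: 1-chloro-N,N,2-trimethylprop-1-en-1-amine (1.1 equiv), CH2Cl2, 0 to 23 °C; then syringe-pump addition to Et3N (3 equiv), toluene, 110 °C, final 0.005 M
Reagents that add atoms: none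
Why: The α-chloroenamine turns acid 6 into acid chloride 7 without free HCl, Et3N then eliminates HCl to the alkyl ketene 8, whose electrophilic carbonyl carbon (future C7) bonds to alkene carbon C1 while the developing positive charge sits on the tertiary carbon C6, which closes onto the ketene α-carbon C5 in an asynchronous thermal [π2s+π2a] cycloaddition. The reaction type is the intramolecular ketene–alkene [2+2] cycloaddition of a ketene joined by three atoms to a trisubstituted alkene, a known route to bicyclo[3.1.1]heptanones with the ketone on a one-carbon bridge. The six-membered ring C7–C1–C2–C3–C4–C5 closes in the 6-exo-trig mode at the alkene (endo at the ketene), and the four-membered ring C1–C6–C5–C7 closes when the enolate-like C5 collapses onto the C6 cation, so the bridged bicycle forms in one operation. The new stereocenters C1 and C5 are locked to each other by the bridged ring and are set by the (R)-carbinol C2: with the tether on the attacked alkene face, the bulky silyloxy group should lie outside, in the alkene plane away from the Z-methyl group, and the C–H bond anti to the incoming ketene, so that the oxygen ends on the side of the carbonyl bridge and anti to the CMe2 bridge. The step needs regioselectivity for the [3.1.1] over the [3.2.0] skeleton, secured by the gem-dimethyl terminus that takes the positive charge, and cycloaddition ahead of ketene dimerisation, secured by slow addition at high dilution. Any minor diastereomer is removed by chromatography at this stage, because it would end as the enantiomer once C2 is oxidised.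

Step 6
Reactants: 9 (1S,2R,5S)-2-[(tert-butyldimethylsilyl)oxy]-6,6-dimethylbicyclo[3.1.1]heptan-7-one
Product: 11 (1S,2R,5R)-6,6-dimethylbicyclo[3.1.1]heptan-2-ol, via hydrazone 10 (not isolated)
Conditions: N2H4·H2O, diethylene glycol, 120 °C; then KOH, 200 °C
Reagents that add atoms: none
Why: Wolff–Kishner reduction (Huang-Minlon procedure) should turn the strained cyclobutanone through hydrazone 10 into the C7 methylene, the hot alkaline glycol should cleave the silyl ether in the same operation, and the bridgehead α-carbons cannot enolise, so no stereocenter is at risk.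

Step 7
Reactants: 11 (1S,2R,5R)-6,6-dimethylbicyclo[3.1.1]heptan-2-ol
Product: 12 (1S,5R)-6,6-dimethylbicyclo[3.1.1]heptan-2-one
Conditions: (nPr4N)RuO4 (5 mol %), N-methylmorpholine N-oxide (1.5 equiv), 4 Å molecular sieves, CH2Cl2, 23 °C
Reagents that add atoms: none
Why: Ley–Griffith oxidation of the secondary alcohol to the ketone under neutral conditions; the bridgehead α-carbon cannot epimerise.

Step 8
Reactants: 12 (1S,5R)-6,6-dimethylbicyclo[3.1.1]heptan-2-one
Product: 13 (1R,5R)-6,6-dimethyl-2-methylidenebicyclo[3.1.1]heptane, (+)-β-pinene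
Conditions: Ph3PCH3Br (2 equiv), KOtBu (1.9 equiv), THF, 0 °C; then 12, 50 °C
Reagents that add atoms: methyltriphenylphosphonium bromide, C[P+](c1ccccc1)(c1ccccc1)c1ccccc1.[Br-]
Why: Wittig methylenation of the bicyclic ketone with the non-stabilised ylide, run with excess ylide in warm THF to overcome competing enolisation at C3.

Step 9
Reactants: 13 (1R,5R)-6,6-dimethyl-2-methylidenebicyclo[3.1.1]heptane; 14 syncarpic acid; 15 2-methylpropanal
Product: 17 (1S,2S,4'R,5R)-6,6,6',6',8',8'-hexamethyl-4'-(propan-2-yl)-3',4'-dihydrospiro[bicyclo[3.1.1]heptane-2,2'-chromene]-5',7'(6'H,8'H)-dione, via enetrione 16 (not isolated)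
Conditions: ethylenediammonium diacetate (20 mol %), 14 (2 equiv), 15 (3 equiv), toluene, 80 °C, sealed tube
Reagents that add atoms: none
Why: Domino Knoevenagel condensation and inverse-electron-demand hetero-Diels–Alder reaction, in which enetrione 16 adds as a 1-oxadiene across the exocyclic alkene with oxygen bonding to the more substituted carbon C2 from the face anti to the CMe2 bridge (spiro center), while C4' is set by the orientation of the heterodiene, which should prefer to lie over the C1–H side that lacks an axial hydrogen, so that 17 is expected together with its C4' epimer and is separated from it by chromatography.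

**Compound list**

1 | methyl 5-chloro-5-oxopentanoate | COC(=O)CCCC(=O)Cl | starting material
2 | (2-methylprop-1-en-1-yl)magnesium bromide | CC(C)=C[Mg]Br | starting material
3 | methyl 7-methyl-5-oxooct-6-enoate | COC(=O)CCCC(=O)C=C(C)C | intermediate
4 | methyl (5R)-5-hydroxy-7-methyloct-6-enoate | COC(=O)CCC[C@@H](O)C=C(C)C | intermediate
5 | methyl (5R)-5-[(tert-butyldimethylsilyl)oxy]-7-methyloct-6-enoate | COC(=O)CCC[C@@H](O[Si](C)(C)C(C)(C)C)C=C(C)C | intermediate
6 | (5R)-5-[(tert-butyldimethylsilyl)oxy]-7-methyloct-6-enoic acid | OC(=O)CCC[C@@H](O[Si](C)(C)C(C)(C)C)C=C(C)C | intermediate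
7 | (5R)-5-[(tert-butyldimethylsilyl)oxy]-7-methyloct-6-enoyl chloride (not isolated) | ClC(=O)CCC[C@@H](O[Si](C)(C)C(C)(C)C)C=C(C)C | intermediate
8 | (5R)-5-[(tert-butyldimethylsilyl)oxy]-7-methylocta-1,6-dien-1-one, the alkyl ketene (not isolated) | O=C=CCC[C@@H](O[Si](C)(C)C(C)(C)C)C=C(C)C | intermediate
9 | (1S,2R,5S)-2-[(tert-butyldimethylsilyl)oxy]-6,6-dimethylbicyclo[3.1.1]heptan-7-one (silyloxy group anti to the CMe2 bridge) | CC(C)(C)[Si](C)(C)O[C@@H]1CC[C@@H]2C(=O)[C@H]1C2(C)C | intermediate
10 | hydrazone of 9 (not isolated) | CC(C)(C)[Si](C)(C)O[C@@H]1CC[C@@H]2C(=NN)[C@H]1C2(C)C | intermediate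
11 | (1S,2R,5R)-6,6-dimethylbicyclo[3.1.1]heptan-2-ol (hydroxyl anti to the CMe2 bridge) | O[C@@H]1CC[C@@H]2C[C@H]1C2(C)C | intermediate
12 | (1S,5R)-6,6-dimethylbicyclo[3.1.1]heptan-2-one, (−)-nopinone | O=C1CC[C@@H]2C[C@H]1C2(C)C | intermediate
13 | (1R,5R)-6,6-dimethyl-2-methylidenebicyclo[3.1.1]heptane, (+)-β-pinene | C=C1CC[C@@H]2C[C@H]1C2(C)C | intermediate
14 | syncarpic acid (2,2,4,4-tetramethylcyclohexane-1,3,5-trione) | CC1(C)C(=O)CC(=O)C(C)(C)C1=O | starting material
15 | 2-methylpropanal | CC(C)C=O | starting material
16 | 2,2,4,4-tetramethyl-6-(2-methylpropylidene)cyclohexane-1,3,5-trione (not isolated) | CC(C)C=C1C(=O)C(C)(C)C(=O)C(C)(C)C1=O | intermediate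
17 | (1S,2S,4'R,5R)-6,6,6',6',8',8'-hexamethyl-4'-(propan-2-yl)-3',4'-dihydrospiro[bicyclo[3.1.1]heptane-2,2'-chromene]-5',7'(6'H,8'H)-dione | CC(C)[C@H]1C[C@]2(CC[C@@H]3C[C@H]2C3(C)C)OC2=C1C(=O)C(C)(C)C(=O)C2(C)C | target

**Step count and risks**

Total step count: 9. Longest linear sequence: 9 steps (1 to 17).

Steps most likely to fail:

1. Step 5. The slow dehydrochlorination to an unactivated monoalkyl ketene may let ketene dimerisation or acylation of the amine outrun the cycloaddition. The facial bias from the silyloxy center may also prove weaker than assumed. The fallback sets out from acid 6 and activates the ketene with a removable chlorine. The dianion of 6 (LDA, THF, −78 °C) is chlorinated with CCl4 to (5R)-5-[(tert-butyldimethylsilyl)oxy]-2-chloro-7-methyloct-6-enoic acid F1, used as the mixture of C2 epimers. The same α-chloroenamine converts it into the acid chloride F2, and Et3N in toluene at 80 °C releases the alkyl chloroketene F3, which is far more electrophilic and less prone to dimerise. Its [2+2] cycloaddition should give the bridgehead chloro ketone F4 with the same facial sense. Radical reduction (Bu3SnH, AIBN, benzene, 80 °C) removes the C5 chlorine with retention at the bridgehead and comes back to the route at 9.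

2. Step 9. The two orientations of the heterodiene over the exocyclic alkene may be poorly discriminated, so that selectivity at C4' is low. Ene reaction or acid-triggered opening of the cyclobutane may also compete. The fallback sets out from 13 and makes the sequence stereoconvergent. The three-component reaction is run as before and the unseparated mixture of 17 and its C4' epimer F5 is dehydrogenated (DDQ, 1,4-dioxane, 80 °C) by hydride abstraction from C4' and loss of a C3' proton to the 2H-chromene F6, in which C4' is trigonal. Hydrogenation of the C3'=C4' bond (H2, Rh/Al2O3, EtOAc, 23 °C) should occur from the face of the pyran ring that carries C3 of the pinane, because the other face is covered by C1 and its bridges. This places the isopropyl group cis to C1 and comes back to the route at 17.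

3. Step 6. Hot alkali may fragment the strained cyclobutanone (retro-aldol-type or Haller–Bauer cleavage once the silyl ether is lost) before the hydrazone is reduced, or desilylation may stay incomplete. The fallback sets out from 9 and avoids strong base. Condensation with p-toluenesulfonylhydrazide (EtOH, 60 °C) gives the tosylhydrazone F7. Reduction with catecholborane (CHCl3, 0 °C), then NaOAc·3H2O at 60 °C, expels sulfinate and N2 from the diazene to give the silyl ether F8. TBAF in THF at 23 °C then frees the alcohol and comes back to the route at 11.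

Further compounds
F1 | step 5 | (5R)-5-[(tert-butyldimethylsilyl)oxy]-2-chloro-7-methyloct-6-enoic acid (mixture at C2) | OC(=O)C(Cl)CC[C@@H](O[Si](C)(C)C(C)(C)C)C=C(C)C
F2 | step 5 | (5R)-5-[(tert-butyldimethylsilyl)oxy]-2-chloro-7-methyloct-6-enoyl chloride (mixture at C2) | ClC(=O)C(Cl)CC[C@@H](O[Si](C)(C)C(C)(C)C)C=C(C)C
F3 | step 5 | (5R)-5-[(tert-butyldimethylsilyl)oxy]-2-chloro-7-methylocta-1,6-dien-1-one, the chloroketene | O=C=C(Cl)CC[C@@H](O[Si](C)(C)C(C)(C)C)C=C(C)C
F4 | step 5 | (1S,2R,5R)-2-[(tert-butyldimethylsilyl)oxy]-5-chloro-6,6-dimethylbicyclo[3.1.1]heptan-7-one | CC(C)(C)[Si](C)(C)O[C@@H]1CC[C@]2(Cl)C(=O)[C@H]1C2(C)C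
F5 | step 9 | (1S,2S,4'S,5R)-6,6,6',6',8',8'-hexamethyl-4'-(propan-2-yl)-3',4'-dihydrospiro[bicyclo[3.1.1]heptane-2,2'-chromene]-5',7'(6'H,8'H)-dione, the C4' epimer of 17 | CC(C)[C@@H]1C[C@]2(CC[C@@H]3C[C@H]2C3(C)C)OC2=C1C(=O)C(C)(C)C(=O)C2(C)C
F6 | step 9 | (1S,2S,5R)-6,6,6',6',8',8'-hexamethyl-4'-(propan-2-yl)spiro[bicyclo[3.1.1]heptane-2,2'-chromene]-5',7'(6'H,8'H)-dione | CC(C)C1=C[C@]2(CC[C@@H]3C[C@H]2C3(C)C)OC2=C1C(=O)C(C)(C)C(=O)C2(C)C
F7 | step 6 | p-toluenesulfonylhydrazone of 9 | CC(C)(C)[Si](C)(C)O[C@@H]1CC[C@@H]2C(=NNS(=O)(=O)c3ccc(C)cc3)[C@H]1C2(C)C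
F8 | step 6 | (1S,2R,5R)-2-[(tert-butyldimethylsilyl)oxy]-6,6-dimethylbicyclo[3.1.1]heptane | CC(C)(C)[Si](C)(C)O[C@@H]1CC[C@@H]2C[C@H]1C2(C)C
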